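(All runs were computed with made-up constants; scatter was added.)

At 3.00 min in the blue run 62.4 % of the Z charged still stood as solid and 18.9 % had become Q, so I counted the balance, 18.7 %, as J in solution.

| setting | blue | Saturday's | Thursday's | Monday's |
|---|---|---|---|---|
| Z | 0.67 M | 0.67 M | 0.67 M | 0.67 M |
| G | 1.01 M | 1.01 M | 1.01 M | 1.01 M |
| X | 0.68 M | 0.600 M | 1.20 M | 2.50 M |
| remark | run made earlier |  |  |  |
| time |  | 3.0 min | 3.0 min | 3.0 min |

blue run (percent of the Z charged)

| time / min | Q / % | Z / % |
|---|---|---|
| 0.200 | 0.7 | 97.8 |
| 0.667 | 1.3 | 90.9 |
| 1.00 | 1.4 | 85.9 |
| 1.50 | 7.0 | 80.0 |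
| 2.50 | 14.2 | 68.8 |
| 3.00 | 18.9 | 62.4 |

(readings scatter by 1 percentage point)

- Z is a solid; its amount is given per volume of the solution
- the analysis behind the earlier runs scatters by 1 percentage point, standard deviation
- steps under discussion: G + X -> L; J + G -> Q; Z <-> J
- at the start none of Z is in solution
- "hardly changes" means that all values lie within two and a half points (for a concentration: within two and a half percent of the largest)
- no earlier run changes the charge of X; that part of a forecast is a guess

* amount of Q at the end, in percent of the Z charged for Saturday's, Thursday's, Monday's, in this order
* the shape of the row from first to last (rises, then falls / falls, then rises / rises all the way / falls all the way / hardly changes)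

I drew the blue curve first. Z fell at 0.141 min⁻¹ of its charge up to 1.00 min, then at 0.117 min⁻¹ from 1.50 min to 3.00 min, a little slower than at first. Q began slowly, with 1.3 % at 0.667 min and 1.4 % at 1.00 min, but these readings scatter by 1 percentage point, so I read neither a flat stretch nor a knee from them. From 1.50 min to 3.00 min Q rose at 0.0793 min⁻¹, slower than Z fell, so J was still filling.

Over that late stretch J averaged 15.8 %. I took cG as about 0.923 M, the charge less what Q had taken, leaving out the unmeasured share of G that went to X. Dividing the Q slope by both gave my reading of the second-order rate constant of J + G → Q, which I call the drain constant, 0.542 M⁻¹ min⁻¹; it carries the scatter of the readings.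

The curve of J bends over where the drain, this constant times cJ and cG, meets the supply from Z. With cG as charged, that crossing, the quasi-steady level of J, lay at 21.4 % of the Z charged, above the 18.7 % reached in the blue run. So I expected Q in the new flasks still to follow the product of cJ and cG at the end. More X should lower cG and so lower Q, by an amount no earlier run could size.

The forecast gave 19 %, 17.5 % and 15 %, shape falls all the way, and it called the size of the drop a guess and the direction firm “The size of this drop is a guess, but the direction is firm.”

The flasks gave 18.5 %, 17.6 % and 15.8 %, shape falls all the way.

    G + X → L (k = 0.00110 M⁻¹ s⁻¹)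
    J + G → Q (k = 0.00940 M⁻¹ s⁻¹)
    Z ⇌ J, rate k3*(cs3 - [J]) while solid is left; crystals form when [J] > cs3 (solubility = 0.320 M, k = 0.00580 s⁻¹)

In Saturday's flask Z went into solution throughout, down to 63.1 %, while J and G made Q. At the end J stood at 18.4 % with 78.0 % of G left, so the drain constant 0.542 M⁻¹ min⁻¹ put the crossing at 27.5 %, above J, and J was being made 1.25 times faster than used up. In Monday's flask 54.7 % of G remained at the end; from 1.50 min to 3.00 min the constant with the mean J and mean G gives Q a gain of 9.3 points, and the flask gained 9.7 points.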